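The rate constants were drawn at random within sensible limits; what happens was integrated by code.

Over a run of 2.0 h at one temperature, what I want from this flask is how long the target lasts once it is made.

    substrate + reagent in the reaction phase → target (k1 = 0.0333 L mol⁻¹ s⁻¹)
    2 substrate → homo dimer (k2 = 0.00273 L mol⁻¹ s⁻¹)
    crystals ⇌ target, rate k3*(cs3 - [target]) while solid is left; crystals form when [target] > cs3 (cs3 = 0.13 M, k3 = 0.181 s⁻¹)
    target → over-reaction product (k4 = 4.40 × 10⁻⁴ s⁻¹)
    reagent in the reaction phase ⇌ reagent in the second phase, rate k5*([reagent in the reaction phase] - [reagent in the second phase]/K5) per volume of the first phase (K5 = 2.1, k5 = 0.00241 s⁻¹)
    target → decomposed product (k6 = 0.00109 s⁻¹)
    target ⇌ product in the second phase, rate k7*([target] - [product in the second phase]/K7) per volume of the first phase (K7 = 24.7, k7 = 0.00350 s⁻¹)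

substrate 0.20 M; reagent in the second phase 0.220 M; time 2.0 h; volume of the second phase over the first 1.0

- ash: doubling the transfer coefficient of step 7, all else as stated
- maple: doubling the amount of reagent in the second phase, all else as stated
- oak: doubling the solubility in step 3, all else as stated
- alder: doubling the dissolution coefficient of step 3, all else as stated

- how much target and product in the second phase and crystals together there is at 2.0 h, in percent of the substrate charged
- concentration of target in solution at 1.0 h, in percent of saturation
- the change that raises the amount of target and product in the second phase and crystals together at 2.0 h, in percent of the substrate charged most ("none" if none brings more than 2 percentage points) (ash / maple / oak / alder / none)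
- amount of target and product in the second phase and crystals together at 2.0 h, in percent of the substrate charged, after alder

- percent here means substrate units held: one homo dimer counts as two
- what is said of target includes product in the second phase and crystals
- a step written with two of one species runs at k times the square of its concentration and takes two of it each time
- in the second phase: reagent in the second phase, product in the second phase; everything else is in the first
- charges count per volume of the first phase; a concentration in a rate is the amount of a species over the volume of its own phase; every rate counts per litre of the first phase
- crystals is a solid; its amount is given per volume of the solution
- run time (flask): 2.0 h

First comes the race for the substrate. The reagent in the reaction phase arrives by transfer and leaves by reaction, and its concentration b starts at nil. With the substrate and the reagent in the second phase taken as charged, the two flows balance at b = 0.0278 M. With b steady, the reaction with reagent is first order in substrate (pseudo-first-order), while the dimer step is second order. Let r be the dimer rate over the reagent rate at the start, here 1.18. Integrating one against the other, the share of substrate that becomes target is f, the natural logarithm of one plus r, divided by r: 66.1%.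

Now the target. My zero is the even split, a partition ratio of one at equal volumes, where the two phases hold the same amount. Here the ratio is 24.7, so the second phase is the target's resting state. In solution the target decays at d = 0.00153 s⁻¹, a half-life of 0.126 h, shorter than the run. Each time dissolved target has the choice, a share w = 69.6% goes into the second phase and the remainder decays. Simulated target comes back at the transfer coefficient over the partition ratio and volume ratio. So I define the storage leak L, the rate constant at which simulated target is lost, as that return rate times the share that decays on return: 0.155 h⁻¹.

I charge the leak over the whole run, a slight overcount, and the yield is f times w times the exponential of minus L times the time: 33.7%. Dissolved target is w times the simulated amount over the partition ratio, which at 1.0 h gives 1.71% of saturation. At the starting pace dissolved target would stand near 0.0369 M, less than the solubility 0.13 M, so I expect no crystals, and alder leaves 33.7%. Doubling the reagent doubles b and gives 40.1%. Doubling the transfer coefficient raises w and the leak together and gives 37.6%. My choice is maple.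

The forecast says 34%, 2.1%, maple and 34% after alder, on the ground that “no crystals form and alder and oak change nothing”.

The flask gives 33.6%, 2.13% of saturation at 1.0 h, 33.6% after alder, and maple as the best change, worth 5.6 percentage points. At 2.00 h crystals stand at 0%, and 32.7% of the 33.6% target lies in the second phase. Starting from 33.6%, the leak L gives 21.1% for the neighbour read at 5.0 h, which reads 21.3%. For this flask left to 20.0 h it gives 2.06%, and the flask reads 2.18%.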